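**Retrosynthetic overview**

- The target is an (S)-3-alkyl-5,7-dimethoxyphthalide. It is reached by acetylation of the side-chain carbinol, after acid unmasking of a silyl ether and a dioxolane.
- Key disconnection: the two lactone bonds to the arene, C3–C3a and C7a–C1, are cut together. This gives 3,5-dimethoxybenzyne and the (R)-α-lithiated N,N-diisopropylcarbamate of the C13 side-chain alcohol. The lactone is the only ring that is built; the benzene ring is bought.
- Feature used: the neighbouring arene carbons C3a and C7a carry the carbinol carbon C3 and the acyl carbon C1, and the C7 methoxy lies next to C7a. A 3-methoxy-type aryne leaves exactly this pattern when a carbanion adds at the carbon remote from OMe and the aryl anion next to OMe takes the acyl group.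
- The carbamate comes from undec-10-enal by catalytic asymmetric addition of a ketal-bearing alkyl(silylmethyl)zinc (sets the side-chain (R) centre), silylation, hydroboration–oxidation and carbamoylation. The aryne source comes from 1-bromo-3,5-dimethoxybenzene by one bromination.

Key step: step 8

Assumption: the lithiated carbamate is taken to add to the aryne with retention at the carbanion carbon (the normal course for non-benzylic, sparteine-complexed lithiated carbamates), so (+)-sparteine is specified; if the addition inverted, (−)-sparteine would be used in the same way.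

**Route**

Step 1
Reactants: 1 1-bromo-3,5-dimethoxybenzene
Product: 2 1,2-dibromo-3,5-dimethoxybenzene
Conditions: NBS (1.0 equiv), MeCN, 0 °C → rt
Reagents that add atoms: N-bromosuccinimide, O=C1CCC(=O)N1Br
Why: Electrophilic aromatic bromination should go to C2, which is ortho to one methoxy and para to the other and less hindered than the site between the two methoxy groups, and one equivalent of NBS should stop at the dibromide.

Step 2
Reactants: 3 2-(2-bromoethyl)-2-methyl-1,3-dioxolane
Product: 4 2-(2-iodoethyl)-2-methyl-1,3-dioxolane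
Conditions: NaI, NaHCO3, acetone, reflux
Reagents that add atoms: sodium iodide, [Na+].[I-]
Why: Finkelstein reaction (SN2 at a primary carbon) driven by precipitation of NaBr, with bicarbonate keeping the ketal away from acid.

Step 3
Reactants: 4 2-(2-iodoethyl)-2-methyl-1,3-dioxolane
Product: 6 [2-(2-methyl-1,3-dioxolan-2-yl)ethyl][(trimethylsilyl)methyl]zinc, via alkylzinc iodide 5 (not isolated)
Conditions: Zn dust (activated with BrCH2CH2Br and Me3SiCl, 3 mol % each), THF, 35 °C; then Me3SiCH2Li (1.0 equiv, pentane), −78 → 0 °C; solvents removed in vacuo, residue extracted with PhMe–hexane, LiI filtered off under Ar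
Reagents that add atoms: zinc, [Zn]; (trimethylsilyl)methyllithium, [Li]C[Si](C)(C)C
Why: Direct insertion of activated zinc into the primary C–I bond gives the alkylzinc iodide (the ketal oxygens sit gamma to zinc, so no beta-elimination is possible), and transmetalation with (trimethylsilyl)methyllithium turns it into a mixed diorganozinc whose silylmethyl group is a non-transferable ligand, while the solvent change removes the lithium iodide that would otherwise promote an uncatalysed racemic addition.

Step 4
Reactants: 6 [2-(2-methyl-1,3-dioxolan-2-yl)ethyl][(trimethylsilyl)methyl]zinc; 7 undec-10-enal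
Product: 8 (3R)-1-(2-methyl-1,3-dioxolan-2-yl)tridec-12-en-3-ol
Conditions: Ti(OiPr)4, (1R,2R)-1,2-bis(trifluoromethanesulfonamido)cyclohexane (8 mol %), PhMe, −20 °C; then H2O
Reagents that add atoms: none
Why: Titanium bis(sulfonamide)-catalysed enantioselective addition of a mixed diorganozinc to an aldehyde, in which only the functionalised alkyl group is transferred because the (trimethylsilyl)methyl group stays on zinc; the (1R,2R) ligand directs alkyl transfer to the Si face (the sense that gives (S)-1-phenylpropan-1-ol from benzaldehyde and Et2Zn), which here is the (R) carbinol because the transferred ketal chain outranks the alkenyl chain.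

Step 5
Reactants: 8 (3R)-1-(2-methyl-1,3-dioxolan-2-yl)tridec-12-en-3-ol
Product: 9 tert-butyl(dimethyl){[(3R)-1-(2-methyl-1,3-dioxolan-2-yl)tridec-12-en-3-yl]oxy}silane
Conditions: TBSCl, imidazole, DMF, rt
Reagents that add atoms: tert-butyldimethylsilyl chloride, CC(C)(C)[Si](C)(C)Cl
Why: Imidazole-promoted silylation of a secondary alcohol gives an ether that is stable to the borane, the alkyllithiums and the aryne chemistry that follow.

Step 6
Reactants: 9 tert-butyl(dimethyl){[(3R)-1-(2-methyl-1,3-dioxolan-2-yl)tridec-12-en-3-yl]oxy}silane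
Product: 11 (11R)-11-[(tert-butyldimethylsilyl)oxy]-13-(2-methyl-1,3-dioxolan-2-yl)tridecan-1-ol, via alkylborane 10 (not isolated)
Conditions: 9-BBN, THF, 0 °C → rt; then NaOH, H2O2, 0 °C → rt
Reagents that add atoms: hydrogen peroxide, OO
Why: Anti-Markovnikov hydroboration of the terminal alkene with 9-BBN and alkaline peroxide oxidation of the C–B bond; silyl ether and ketal are inert and the carbinol centre is untouched.

Step 7
Reactants: 11 (11R)-11-[(tert-butyldimethylsilyl)oxy]-13-(2-methyl-1,3-dioxolan-2-yl)tridecan-1-ol; 12 N,N-di(propan-2-yl)carbamoyl chloride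
Product: 13 (11R)-11-[(tert-butyldimethylsilyl)oxy]-13-(2-methyl-1,3-dioxolan-2-yl)tridecyl N,N-di(propan-2-yl)carbamate
Conditions: Et3N, DMAP (cat.), CH2Cl2, reflux
Reagents that add atoms: none
Why: O-Carbamoylation of the only free (primary) hydroxyl by acyl substitution gives the hindered carbamate that directs and stabilises alpha-lithiation.

Step 8
Reactants: 13 (11R)-11-[(tert-butyldimethylsilyl)oxy]-13-(2-methyl-1,3-dioxolan-2-yl)tridecyl N,N-di(propan-2-yl)carbamate; 2 1,2-dibromo-3,5-dimethoxybenzene
Product: 19 (3S)-3-[(10R)-10-[(tert-butyldimethylsilyl)oxy]-12-(2-methyl-1,3-dioxolan-2-yl)dodecyl]-5,7-dimethoxy-2-benzofuran-1(3H)-one, via lithiated carbamate 14 (not isolated), via bromoaryllithium 15 (not isolated), via 3,5-dimethoxybenzyne 16 (not isolated), via aryllithium adduct 17 (not isolated), via hydroxy amide 18 (not isolated)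
Conditions: s-BuLi, (+)-sparteine, Et2O, −78 °C, 5 h; then 15 (pre-formed from 2, n-BuLi, THF, −100 °C) added slowly, −78 → −50 °C, then rt; AcOH quench; then CSA (0.3 equiv), PhMe, 80 °C
Reagents that add atoms: none
Why: Proposed new method: (+)-sparteine/s-BuLi should remove the pro-R hydrogen of the O–CH2 group to give the configurationally stable (R)-lithiocarbamate 14, which is expected to add across the strained triple bond of aryne 16 (set free from 15 by loss of LiBr) in a four-centre syn carbolithiation with retention at carbon, so that the aryl carbon takes the place of lithium and C3 becomes (S); the closest known reactions are the stereoretentive electrophilic trapping of sparteine-complexed lithiated alkyl carbamates and the carbolithiation of arynes with intramolecular capture of the new aryllithium. Regioselectivity comes from the methoxy group flanking the aryne, whose inductive pull and ring distortion send the carbanion to the distal aryne carbon (C3–C3a bond) and leave lithium on the carbon next to OMe, the future C7a. Aryllithium 17 then lies four atoms from the carbamoyl carbon and attacks it in a 5-exo-trig closure (C7a–C1 bond), as in anionic Fries-type carbamoyl transfers. The tetrahedral adduct is expected to expel the better leaving group, the benzylic alkoxide, giving the lithium alkoxide of hydroxy amide 18, which also removes the acidic benzylic C–H next to a carbamate and so protects C3 from epimerisation. After the acetic acid quench, CSA (and the diisopropylammonium sulfonate it becomes as the amine is released) promotes 5-exo-trig attack of the hydroxyl on the twisted benzamide carbonyl with loss of diisopropylamine, reclosing the five-membered lactone without touching the C3–O bond. The step needs chemoselectivity for 14 over the only other carbanion present, which the hindered, weakly nucleophilic character of 15 and its slow addition should provide, and the remote silyl ether and ketal are inert to all the bases used.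

Step 9
Reactants: 19 (3S)-3-[(10R)-10-[(tert-butyldimethylsilyl)oxy]-12-(2-methyl-1,3-dioxolan-2-yl)dodecyl]-5,7-dimethoxy-2-benzofuran-1(3H)-one
Product: 20 (3S)-3-[(10R)-10-hydroxy-13-oxotetradecyl]-5,7-dimethoxy-2-benzofuran-1(3H)-one
Conditions: 2 M HCl (aq.), THF, rt
Reagents that add atoms: water, O
Why: Acid-catalysed ketal hydrolysis and protodesilylation of the secondary silyl ether in one operation; the phthalide tolerates aqueous acid and C3 cannot ionise because both methoxy groups are meta to it.

Step 10
Reactants: 20 (3S)-3-[(10R)-10-hydroxy-13-oxotetradecyl]-5,7-dimethoxy-2-benzofuran-1(3H)-one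
Product: 21 (3S)-3-[(10R)-10-acetoxy-13-oxotetradecyl]-5,7-dimethoxy-2-benzofuran-1(3H)-one (CNP0131579.2)
Conditions: Ac2O, pyridine, DMAP (cat.), CH2Cl2, 0 °C → rt
Reagents that add atoms: acetic anhydride, CC(=O)OC(C)=O
Why: DMAP-catalysed acetylation of the secondary alcohol (acyl substitution), which also drains any cyclic hemiketal through the open hydroxy ketone; neither stereocentre takes part.

**Compound list**

1 | 1-bromo-3,5-dimethoxybenzene | COc1cc(Br)cc(OC)c1 | starting material
2 | 1,2-dibromo-3,5-dimethoxybenzene | COc1cc(OC)c(Br)c(Br)c1 | intermediate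
3 | 2-(2-bromoethyl)-2-methyl-1,3-dioxolane | CC1(CCBr)OCCO1 | starting material
4 | 2-(2-iodoethyl)-2-methyl-1,3-dioxolane | CC1(CCI)OCCO1 | intermediate
5 | iodo[2-(2-methyl-1,3-dioxolan-2-yl)ethyl]zinc (not isolated) | CC1(CC[Zn]I)OCCO1 | intermediate
6 | [2-(2-methyl-1,3-dioxolan-2-yl)ethyl][(trimethylsilyl)methyl]zinc | CC1(CC[Zn]C[Si](C)(C)C)OCCO1 | intermediate
7 | undec-10-enal | C=CCCCCCCCCC=O | starting material
8 | (3R)-1-(2-methyl-1,3-dioxolan-2-yl)tridec-12-en-3-ol | C=CCCCCCCCC[C@H](CCC1(C)OCCO1)O | intermediate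
9 | tert-butyl(dimethyl){[(3R)-1-(2-methyl-1,3-dioxolan-2-yl)tridec-12-en-3-yl]oxy}silane | C=CCCCCCCCC[C@H](CCC1(C)OCCO1)O[Si](C)(C)C(C)(C)C | intermediate
10 | 9-[(11R)-11-[(tert-butyldimethylsilyl)oxy]-13-(2-methyl-1,3-dioxolan-2-yl)tridecyl]-9-borabicyclo[3.3.1]nonane (not isolated) | C1CC2CCCC(C1)B2CCCCCCCCCC[C@H](CCC3(C)OCCO3)O[Si](C)(C)C(C)(C)C | intermediate
11 | (11R)-11-[(tert-butyldimethylsilyl)oxy]-13-(2-methyl-1,3-dioxolan-2-yl)tridecan-1-ol | OCCCCCCCCCC[C@H](CCC1(C)OCCO1)O[Si](C)(C)C(C)(C)C | intermediate
12 | N,N-di(propan-2-yl)carbamoyl chloride | CC(C)N(C(C)C)C(Cl)=O | starting material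
13 | (11R)-11-[(tert-butyldimethylsilyl)oxy]-13-(2-methyl-1,3-dioxolan-2-yl)tridecyl N,N-di(propan-2-yl)carbamate | CC(C)N(C(C)C)C(=O)OCCCCCCCCCC[C@H](CCC1(C)OCCO1)O[Si](C)(C)C(C)(C)C | intermediate
14 | (1R,11R)-11-[(tert-butyldimethylsilyl)oxy]-1-lithio-13-(2-methyl-1,3-dioxolan-2-yl)tridecyl N,N-di(propan-2-yl)carbamate, as its (+)-sparteine complex (not isolated) | CC(C)N(C(C)C)C(=O)O[C@H]([Li])CCCCCCCCC[C@H](CCC1(C)OCCO1)O[Si](C)(C)C(C)(C)C | intermediate
15 | (2-bromo-4,6-dimethoxyphenyl)lithium (not isolated) | [Li]c1c(Br)cc(OC)cc1OC | intermediate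
16 | 3,5-dimethoxybenzyne (1,2-didehydro-3,5-dimethoxybenzene; not isolated) | COC1=CC(OC)=CC#C1 | intermediate
17 | (1S,11R)-11-[(tert-butyldimethylsilyl)oxy]-1-(2-lithio-3,5-dimethoxyphenyl)-13-(2-methyl-1,3-dioxolan-2-yl)tridecyl N,N-di(propan-2-yl)carbamate (not isolated) | COc1cc(OC)c([Li])c(c1)[C@H](CCCCCCCCC[C@H](CCC2(C)OCCO2)O[Si](C)(C)C(C)(C)C)OC(=O)N(C(C)C)C(C)C | intermediate
18 | 2-[(1S,11R)-11-[(tert-butyldimethylsilyl)oxy]-1-hydroxy-13-(2-methyl-1,3-dioxolan-2-yl)tridecyl]-4,6-dimethoxy-N,N-di(propan-2-yl)benzamide, first formed as its lithium alkoxide (not isolated) | COc1cc(OC)c(C(=O)N(C(C)C)C(C)C)c(c1)[C@@H](O)CCCCCCCCC[C@H](CCC2(C)OCCO2)O[Si](C)(C)C(C)(C)C | intermediate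
19 | (3S)-3-[(10R)-10-[(tert-butyldimethylsilyl)oxy]-12-(2-methyl-1,3-dioxolan-2-yl)dodecyl]-5,7-dimethoxy-2-benzofuran-1(3H)-one | COc1cc(OC)c2c(c1)[C@H](CCCCCCCCC[C@H](CCC3(C)OCCO3)O[Si](C)(C)C(C)(C)C)OC2=O | intermediate
20 | (3S)-3-[(10R)-10-hydroxy-13-oxotetradecyl]-5,7-dimethoxy-2-benzofuran-1(3H)-one | COc1cc(OC)c2c(c1)[C@H](CCCCCCCCC[C@H](CCC(C)=O)O)OC2=O | intermediate
21 | (3S)-3-[(10R)-10-acetoxy-13-oxotetradecyl]-5,7-dimethoxy-2-benzofuran-1(3H)-one | COc1cc(OC)c2c(c1)[C@H](CCCCCCCCC[C@H](CCC(C)=O)OC(C)=O)OC2=O | target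

**Step count**

Total: 10 steps. Longest linear sequence: 9 steps (3 → 4 → 6 → 8 → 9 → 11 → 13 → 19 → 20 → 21, steps 2–10); step 1 is a one-step branch.

**Steps most likely to fail**

Step 8 (proposed new method). Several processes may defeat it:
- The lithiated carbamate may decompose or lose configuration at the temperature needed for loss of LiBr.
- Bromine–lithium exchange or proton transfer may compete with carbolithiation, and the bromoaryllithium may add to the aryne itself.
- Carbamoyl transfer may lag behind, so that the benzylic carbamate is deprotonated and C3 erodes.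
- Lactonisation of the hindered amide may be slow. Material that loses the silyl ether or ketal here still converges in step 9.

The fallback uses known chemistry, sets out from carbamate 13 and returns at phthalide 19. The same (+)-sparteine lithiation is followed by borylation with commercial 2-(3,5-dimethoxyphenyl)-4,4,5,5-tetramethyl-1,3,2-dioxaborolane and stereospecific 1,2-aryl migration (MgBr2·OEt2, Et2O, reflux). This should give 2-[(1S,11R)-11-[(tert-butyldimethylsilyl)oxy]-1-(3,5-dimethoxyphenyl)-13-(2-methyl-1,3-dioxolan-2-yl)tridecyl]-4,4,5,5-tetramethyl-1,3,2-dioxaborolane F1. Oxidation with NaOH/H2O2 proceeds with retention to (1S,11R)-11-[(tert-butyldimethylsilyl)oxy]-1-(3,5-dimethoxyphenyl)-13-(2-methyl-1,3-dioxolan-2-yl)tridecan-1-ol F2. NBS in MeCN at 0 °C should brominate the ring ortho to the side chain and para to a methoxy group, giving (1S,11R)-1-(2-bromo-3,5-dimethoxyphenyl)-11-[(tert-butyldimethylsilyl)oxy]-13-(2-methyl-1,3-dioxolan-2-yl)tridecan-1-ol F3. Palladium-catalysed carbonylative lactonisation (Pd(OAc)2, dppf, CO, K2CO3, DMF, 90 °C) then closes the lactone to 19.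

Step 4. What may go wrong: insufficient facial selectivity with an unbranched aldehyde, residual lithium iodide from step 3 opening an uncatalysed racemic pathway, sluggish transfer of the functionalised alkyl group from the mixed zinc reagent, or aldol self-condensation of the aldehyde. Any enantiomeric deficit becomes a diastereomer of the target.

The fallback needs no organozinc reagent; it sets out from undec-10-enal 7 and returns at silyl ether 9. Corey–Chaykovsky methylenation (trimethylsulfonium iodide, KOtBu, DMSO–THF) gives racemic 2-(dec-9-en-1-yl)oxirane F4. Hydrolytic kinetic resolution with (R,R)-N,N'-bis(3,5-di-tert-butylsalicylidene)-1,2-cyclohexanediaminocobalt acetate (trivalent cobalt) and 0.55 equiv of water leaves (2R)-2-(dec-9-en-1-yl)oxirane F5. The lithium aza-enolate of acetone N,N-dimethylhydrazone opens F5 at its CH2 terminus to (5R)-5-hydroxypentadec-14-en-2-one N,N-dimethylhydrazone F6. Silylation (TBSCl, imidazole) gives (5R)-5-[(tert-butyldimethylsilyl)oxy]pentadec-14-en-2-one N,N-dimethylhydrazone F7. Mild hydrazone hydrolysis (Cu(OAc)2, THF–H2O) releases (5R)-5-[(tert-butyldimethylsilyl)oxy]pentadec-14-en-2-one F8. Ketalisation with 1,2-bis(trimethylsilyloxy)ethane and catalytic TMSOTf (CH2Cl2, −78 °C) gives 9.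

Step 9. What may go wrong: the liberated 4-hydroxy ketone may close to the five-membered hemiketal and dehydrate to a dihydrofuran under acid, or desilylation may be incomplete.

The fallback sets out from 19 and returns at target 21, never exposing a free hydroxy ketone. Buffered fluoride (TBAF, AcOH, THF) removes only the silyl group to give (3S)-3-[(10R)-10-hydroxy-12-(2-methyl-1,3-dioxolan-2-yl)dodecyl]-5,7-dimethoxy-2-benzofuran-1(3H)-one F9. Acetylation (Ac2O, pyridine, DMAP) gives (3S)-3-[(10R)-10-acetoxy-12-(2-methyl-1,3-dioxolan-2-yl)dodecyl]-5,7-dimethoxy-2-benzofuran-1(3H)-one F10. Mild ketal hydrolysis (PPTS, wet acetone, 50 °C) then gives 21.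

**Further compounds**

F1 | step 8 | 2-[(1S,11R)-11-[(tert-butyldimethylsilyl)oxy]-1-(3,5-dimethoxyphenyl)-13-(2-methyl-1,3-dioxolan-2-yl)tridecyl]-4,4,5,5-tetramethyl-1,3,2-dioxaborolane | COc1cc(OC)cc(c1)[C@@H](B2OC(C)(C)C(C)(C)O2)CCCCCCCCC[C@H](CCC3(C)OCCO3)O[Si](C)(C)C(C)(C)C
F2 | step 8 | (1S,11R)-11-[(tert-butyldimethylsilyl)oxy]-1-(3,5-dimethoxyphenyl)-13-(2-methyl-1,3-dioxolan-2-yl)tridecan-1-ol | COc1cc(OC)cc(c1)[C@@H](O)CCCCCCCCC[C@H](CCC2(C)OCCO2)O[Si](C)(C)C(C)(C)C
F3 | step 8 | (1S,11R)-1-(2-bromo-3,5-dimethoxyphenyl)-11-[(tert-butyldimethylsilyl)oxy]-13-(2-methyl-1,3-dioxolan-2-yl)tridecan-1-ol | COc1cc(OC)c(Br)c(c1)[C@@H](O)CCCCCCCCC[C@H](CCC2(C)OCCO2)O[Si](C)(C)C(C)(C)C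
F4 | step 4 | racemic 2-(dec-9-en-1-yl)oxirane | C=CCCCCCCCCC1CO1
F5 | step 4 | (2R)-2-(dec-9-en-1-yl)oxirane | C=CCCCCCCCC[C@@H]1CO1
F6 | step 4 | (5R)-5-hydroxypentadec-14-en-2-one N,N-dimethylhydrazone | C=CCCCCCCCC[C@H](CCC(C)=NN(C)C)O
F7 | step 4 | (5R)-5-[(tert-butyldimethylsilyl)oxy]pentadec-14-en-2-one N,N-dimethylhydrazone | C=CCCCCCCCC[C@H](CCC(C)=NN(C)C)O[Si](C)(C)C(C)(C)C
F8 | step 4 | (5R)-5-[(tert-butyldimethylsilyl)oxy]pentadec-14-en-2-one | C=CCCCCCCCC[C@H](CCC(C)=O)O[Si](C)(C)C(C)(C)C
F9 | step 9 | (3S)-3-[(10R)-10-hydroxy-12-(2-methyl-1,3-dioxolan-2-yl)dodecyl]-5,7-dimethoxy-2-benzofuran-1(3H)-one | COc1cc(OC)c2c(c1)[C@H](CCCCCCCCC[C@H](CCC3(C)OCCO3)O)OC2=O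
F10 | step 9 | (3S)-3-[(10R)-10-acetoxy-12-(2-methyl-1,3-dioxolan-2-yl)dodecyl]-5,7-dimethoxy-2-benzofuran-1(3H)-one | COc1cc(OC)c2c(c1)[C@H](CCCCCCCCC[C@H](CCC3(C)OCCO3)OC(C)=O)OC2=O
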